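Locants follow the 1-benzoxepine numbering of the target (O1, C2–C5, C5a, C6–C9, C9a) and are used for all intermediates.

**Retrosynthetic overview**
- Endgame: the 4-OH and 3-methylidene groups come from base-induced opening of the 3,4-epoxide of the 3-methyl-3-ene. Both C–Br bonds come from one double Appel reaction, with C7–Br formed by inversion of the axial alcohol of a C7 ketone.
- Key disconnection C9–C9a: the bicyclic C7 ketone comes from a monocyclic 2-methylidene-oxepine bearing a CMe2–CO–CH=CH2 chain on C5a. H-atom transfer to the enol ether gives the C9a radical, which closes the carbocycle on the vinyl ketone.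
- Enabling feature: C9a is both the O1-bearing carbon of the oxepane and the methyl-bearing fusion carbon, so it is the H• adduct of a lactone-derived C=CH2. C9 lies β to C7, the bromine-bearing carbon of the cyclohexane, so at ketone level C9 is a Giese acceptor. Quaternary C6 between them blocks enolisation and folds the chain.
- The enol ether comes from Tebbe methylenation of a seven-membered lactone. The lactone comes from RCM of the ester of an Evans-allylated acid (sets C5a) with a CBS-derived allylic alcohol (sets C2).
- Ring order: oxepine first (RCM), cyclohexane second (key step), then a transient oxirane that is opened in the last step.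

Key step: step 12

Remark: compounds 1, 2 and 9 and all reagents named under the conditions are taken to be commercial.

**Step 1**
Reactants: 1 2,2-dimethylsuccinic anhydride; 2 (4S)-4-benzyl-1,3-oxazolidin-2-one
Product: 3 4-[(4S)-4-benzyl-2-oxo-1,3-oxazolidin-3-yl]-2,2-dimethyl-4-oxobutanoic acid
Conditions: 2, n-BuLi, THF, −78 °C; then 1, −78 → 0 °C; 1 M HCl
Reagents that add atoms: none
Why: N-Acylation of the lithiated oxazolidinone by anhydride opening should occur at the carbonyl next to CH2, because the other carbonyl is shielded by the gem-dimethyl group; no stereocentre is formed.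

**Step 2**
Reactants: 3 imide acid
Product: 5 4-[(4S)-4-benzyl-2-oxo-1,3-oxazolidin-3-yl]-N-methoxy-N,2,2-trimethyl-4-oxobutanamide, via acid chloride 4 (not isolated)
Conditions: (COCl)2, cat. DMF, CH2Cl2, 0 °C → rt; then MeNH(OMe)·HCl, pyridine, 0 °C
Reagents that add atoms: N,O-dimethylhydroxylamine hydrochloride, CNOC.Cl; oxalyl chloride, O=C(Cl)C(=O)Cl (chlorine of 4)
Why: Acid chloride formation and Weinreb amide synthesis turn the hindered carboxyl group into an acyl donor without α-hydrogen that will later stop at the ketone stage; no stereocentre is touched.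

**Step 3**
Reactants: 5 Weinreb amide imide
Product: 6 (3S)-3-{[(4S)-4-benzyl-2-oxo-1,3-oxazolidin-3-yl]carbonyl}-N-methoxy-N,2,2-trimethylhex-5-enamide
Conditions: NaHMDS, THF, −78 °C; allyl iodide, −78 → −40 °C
Reagents that add atoms: allyl iodide, C=CCI
Why: Evans asymmetric alkylation: the chelated (Z)-sodium enolate should be allylated on the face opposite the 4-benzyl group, which sets the future C5a as S.

**Step 4**
Reactants: 6 allylated imide
Product: 8 (2S)-2-{1-[methoxy(methyl)amino]-2-methyl-1-oxopropan-2-yl}pent-4-enoic acid, via peroxy acid 7 (not isolated)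
Conditions: LiOH, H2O2, THF–H2O, 0 °C; Na2SO3; HCl to pH 2
Reagents that add atoms: hydrogen peroxide, OO
Why: Hydroperoxide cleavage of the Evans imide attacks the exocyclic carbonyl even in hindered imides, sulfite reduces the peroxy acid, and the α-stereocentre should not epimerise at 0 °C.

**Step 5**
Reactants: 9 (tert-butyldimethylsilyloxy)acetaldehyde
Product: 10 rac-1-[(tert-butyldimethylsilyl)oxy]-3-methylbut-3-en-2-ol
Conditions: isopropenylmagnesium bromide, THF, −78 → 0 °C; aq. work-up
Reagents that add atoms: isopropenylmagnesium bromide, CC(=C)[Mg]Br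
Why: Grignard 1,2-addition gives the racemic allylic alcohol, whose stereocentre is erased in the next step.

**Step 6**
Reactants: 10 racemic allylic alcohol
Product: 11 1-[(tert-butyldimethylsilyl)oxy]-3-methylbut-3-en-2-one
Conditions: Dess–Martin periodinane, CH2Cl2, 0 °C → rt
Reagents that add atoms: none
Why: Dess–Martin oxidation gives the enone under near-neutral conditions that leave the silyl ether and the 1,1-disubstituted alkene untouched.

**Step 7**
Reactants: 11 enone
Product: 12 (2R)-1-[(tert-butyldimethylsilyl)oxy]-3-methylbut-3-en-2-ol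
Conditions: (R)-Me-CBS (20 mol %), catecholborane, toluene, −78 °C; aq. work-up
Reagents that add atoms: none
Why: Corey–Bakshi–Shibata reduction: isopropenyl acts as the large and CH2OTBS as the small substituent, so the (R)-catalyst should give the 2R alcohol (future C2), and catecholborane at −78 °C avoids hydroboration.

**Step 8**
Reactants: 8 acid; 12 (2R)-alcohol
Product: 14 (2R)-1-[(tert-butyldimethylsilyl)oxy]-3-methylbut-3-en-2-yl (2S)-2-{1-[methoxy(methyl)amino]-2-methyl-1-oxopropan-2-yl}pent-4-enoate, via mixed anhydride 13 (not isolated)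
Conditions: 2,4,6-trichlorobenzoyl chloride, Et3N, toluene, rt; then 12, DMAP, rt
Reagents that add atoms: 2,4,6-trichlorobenzoyl chloride, O=C(Cl)c1c(Cl)cc(Cl)cc1Cl (acyl group of 13)
Why: Yamaguchi esterification activates the hindered acid as a mixed anhydride that DMAP transfers to the secondary alcohol without touching either stereocentre.

**Step 9**
Reactants: 14 diene ester
Product: 15 (3S,7R)-7-{[(tert-butyldimethylsilyl)oxy]methyl}-3-{1-[methoxy(methyl)amino]-2-methyl-1-oxopropan-2-yl}-6-methyl-4,7-dihydrooxepin-2(3H)-one
Conditions: Hoveyda–Grubbs II (10 mol %), toluene (2 mM), 80 °C, Ar sparge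
Reagents that add atoms: none
Why: Ring-closing metathesis starts at the monosubstituted allyl terminus and closes onto the isopropenyl group, giving the seven-membered lactone with the ring-(Z) trisubstituted C3=C4 bond.

**Step 10**
Reactants: 15 lactone
Product: 16 2-[(3S,7R)-7-{[(tert-butyldimethylsilyl)oxy]methyl}-6-methyl-2-methylidene-2,3,4,7-tetrahydrooxepin-3-yl]-N-methoxy-N,2-dimethylpropanamide
Conditions: Tebbe reagent (1.05 equiv), pyridine (cat.), THF–toluene, −40 → 0 °C; aq. NaOH quench
Reagents that add atoms: Tebbe reagent, [CH2-2].[Cl-].C[Al+]C.[Ti+4].c1cc[cH-]c1.c1cc[cH-]c1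
Why: Tebbe methylenation: the nucleophilic titanium methylidene should take the more electrophilic and more accessible lactone carbonyl rather than the neopentyl Weinreb amide, and the low temperature keeps the allyl vinyl ether product from Claisen rearrangement.

**Step 11**
Reactants: 16 exocyclic enol ether
Product: 17 4-[(3S,7R)-7-{[(tert-butyldimethylsilyl)oxy]methyl}-6-methyl-2-methylidene-2,3,4,7-tetrahydrooxepin-3-yl]-4-methylpent-1-en-3-one
Conditions: vinylmagnesium bromide (3 equiv), THF, 0 °C; poured into cold pH 7 phosphate buffer; used at once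
Reagents that add atoms: vinylmagnesium bromide, C=C[Mg]Br
Why: Weinreb ketone synthesis: the chelated tetrahedral adduct persists until the neutral quench, so a single addition should give the vinyl ketone while the base-stable enol ether survives.

**Step 12**
Reactants: 17 enol ether vinyl ketone
Product: 18 (2R,5aS,9aS)-2-{[(tert-butyldimethylsilyl)oxy]methyl}-3,6,6,9a-tetramethyl-2,5,5a,8,9,9a-hexahydro-1-benzoxepin-7(6H)-one
Conditions: Fe(dibm)3 (15 mol %), PhSiH2(Oi-Pr) (2 equiv), Na2HPO4, i-PrOH–THF 1:1 (0.01 M), 23 °C
Reagents that add atoms: none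
Why: An iron hydride formed from Fe(III) and the silane transfers H• to the terminal carbon of the exocyclic enol ether (this CH2 becomes the 9a-methyl group), the nucleophilic O1-stabilised tertiary radical at C9a adds to C9, the unsubstituted β-carbon of the vinyl ketone, and the α-keto radical is reduced by Fe(II) and protonated by i-PrOH to the C7 ketone. The closest known reaction type is the MHAT-initiated reductive olefin coupling (HAT/Giese addition), which has been run with enol ethers and lactone-derived exo-glycals as donors and with vinyl ketones as acceptors. Only the cyclohexanone ring is closed, in the 6-endo-trig mode; 5-exo attack at the α-carbon is polarity-mismatched, and the gem-dimethyl group at C6 speeds the closure. C9a is the only new stereocentre: the radical is planar, the 2-CH2OTBS group is held pseudo-axial on the α-face by A(1,2) strain with the 3-methyl group and screens that face across O1, so C9 should bond on the β-face through a chair-like transition state with C5a–C5 and C9a–O1 equatorial (the arrangement that gives trans-decalins in radical polyene cyclisations), which gives the trans fusion with the 9a-methyl cis to the C2 side chain. The step needs HAT to the 1,1-disubstituted enol ether rather than to C3=C4 or the enone: C3=C4 is trisubstituted, flanked by branched C2 and gives a less stabilised radical with no acceptor in reach, the enone is electron-poor and a poor H• acceptor, and Na2HPO4 protects the acid-labile enol ether.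

**Step 13**
Reactants: 18 bicyclic ketone
Product: 19 (2R,5aS,7R,9aS)-2-{[(tert-butyldimethylsilyl)oxy]methyl}-3,6,6,9a-tetramethyl-2,5,5a,6,7,8,9,9a-octahydro-1-benzoxepin-7-ol
Conditions: L-Selectride, THF, −78 → −40 °C; aq. work-up
Reagents that add atoms: none
Why: Diastereoselective ketone reduction: the bulky borohydride avoids the axial trajectory past H-5a and H-9 and delivers hydride equatorially, which should give the axial 7R alcohol as with 4,4-dimethyl-3-oxo terpenoids.

**Step 14**
Reactants: 19 silyl ether alcohol
Product: 20 (2R,5aS,7R,9aS)-2-(hydroxymethyl)-3,6,6,9a-tetramethyl-2,5,5a,6,7,8,9,9a-octahydro-1-benzoxepin-7-ol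
Conditions: TBAF, THF, 0 °C → rt
Reagents that add atoms: none
Why: Fluoride desilylation frees the primary alcohol and affects no other group or stereocentre.

**Step 15**
Reactants: 20 diol
Product: 21 (2R,5aS,7S,9aS)-7-bromo-2-(bromomethyl)-3,6,6,9a-tetramethyl-2,5,5a,6,7,8,9,9a-octahydro-1-benzoxepine
Conditions: CBr4 (5 equiv), PPh3 (5 equiv), 2,6-lutidine, toluene, 0 → 70 °C
Reagents that add atoms: carbon tetrabromide, BrC(Br)(Br)Br
Why: Double Appel reaction: the primary alcohol is substituted directly, and bromide should displace the axial secondary alkoxyphosphonium ion from the equatorial side with inversion, giving the equatorial 7S bromide.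

**Step 16**
Reactants: 21 dibromide
Product: 22 (2R,3R,4R,5aS,7S,9aS)-3,4-epoxide of 21 with the oxirane oxygen on the face of H-2 and H-5a
Conditions: mCPBA, CH2Cl2, 0 °C
Reagents that add atoms: 3-chloroperbenzoic acid, O=C(OO)c1cccc(Cl)c1
Why: Prilezhaev epoxidation of the only alkene should occur on the β-face, opposite the pseudo-axial 2-CH2Br and the axial 9a-methyl group, which sets C3 and C4 as R,R.

**Step 17**
Reactants: 22 epoxide
Product: 23 (2R,4R,5aS,7S,9aS)-7-bromo-2-(bromomethyl)-6,6,9a-trimethyl-3-methylidenedecahydro-1-benzoxepin-4-ol (target)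
Conditions: Et2Al(TMP) [TMP-H, n-BuLi; Et2AlCl], toluene, 0 °C; aq. work-up
Reagents that add atoms: none
Why: Yamamoto-type epoxide-to-allylic-alcohol isomerisation: aluminium binds the oxirane oxygen and the hindered amide removes a proton from the unhindered 3-methyl group in a syn elimination, so C3–O breaks, the exocyclic methylene forms and the untouched C4–O bond keeps C4 as R.

**Compound list**
1 | 2,2-dimethylsuccinic anhydride | CC1(C)CC(=O)OC1=O | starting material
2 | (4S)-4-benzyl-1,3-oxazolidin-2-one | O=C1N[C@@H](Cc2ccccc2)CO1 | starting material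
3 | 4-[(4S)-4-benzyl-2-oxo-1,3-oxazolidin-3-yl]-2,2-dimethyl-4-oxobutanoic acid | OC(=O)C(C)(C)CC(=O)N1[C@@H](Cc2ccccc2)COC1=O | intermediate
4 | acid chloride of 3 | ClC(=O)C(C)(C)CC(=O)N1[C@@H](Cc2ccccc2)COC1=O | intermediate
5 | Weinreb amide imide | CON(C)C(=O)C(C)(C)CC(=O)N1[C@@H](Cc2ccccc2)COC1=O | intermediate
6 | (3S)-allylated imide | C=CC[C@@H](C(C)(C)C(=O)N(C)OC)C(=O)N1[C@@H](Cc2ccccc2)COC1=O | intermediate
7 | (2S)-peroxy acid | C=CC[C@@H](C(C)(C)C(=O)N(C)OC)C(=O)OO | intermediate
8 | (2S)-2-{1-[methoxy(methyl)amino]-2-methyl-1-oxopropan-2-yl}pent-4-enoic acid | C=CC[C@@H](C(C)(C)C(=O)N(C)OC)C(=O)O | intermediate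
9 | (tert-butyldimethylsilyloxy)acetaldehyde | O=CCO[Si](C)(C)C(C)(C)C | starting material
10 | rac-1-[(tert-butyldimethylsilyl)oxy]-3-methylbut-3-en-2-ol | OC(CO[Si](C)(C)C(C)(C)C)C(C)=C | intermediate
11 | 1-[(tert-butyldimethylsilyl)oxy]-3-methylbut-3-en-2-one | O=C(CO[Si](C)(C)C(C)(C)C)C(C)=C | intermediate
12 | (2R)-1-[(tert-butyldimethylsilyl)oxy]-3-methylbut-3-en-2-ol | O[C@@H](CO[Si](C)(C)C(C)(C)C)C(C)=C | intermediate
13 | mixed 2,4,6-trichlorobenzoic anhydride of 8 | C=CC[C@@H](C(C)(C)C(=O)N(C)OC)C(=O)OC(=O)c1c(Cl)cc(Cl)cc1Cl | intermediate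
14 | diene ester of 8 and 12 | C=CC[C@@H](C(C)(C)C(=O)N(C)OC)C(=O)O[C@@H](CO[Si](C)(C)C(C)(C)C)C(C)=C | intermediate
15 | (3S,7R)-oxepinone (lactone) | CC1=CC[C@@H](C(C)(C)C(=O)N(C)OC)C(=O)O[C@H]1CO[Si](C)(C)C(C)(C)C | intermediate
16 | (3S,7R)-2-methylidene-oxepine Weinreb amide | CC1=CC[C@@H](C(C)(C)C(=O)N(C)OC)C(=C)O[C@H]1CO[Si](C)(C)C(C)(C)C | intermediate
17 | (3S,7R)-2-methylidene-oxepine vinyl ketone | CC1=CC[C@@H](C(C)(C)C(=O)C=C)C(=C)O[C@H]1CO[Si](C)(C)C(C)(C)C | intermediate
18 | (2R,5aS,9aS)-bicyclic C7 ketone | CC1=CC[C@H]2C(C)(C)C(=O)CC[C@]2(C)O[C@H]1CO[Si](C)(C)C(C)(C)C | intermediate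
19 | (2R,5aS,7R,9aS)-axial C7 alcohol | CC1=CC[C@H]2C(C)(C)[C@H](O)CC[C@]2(C)O[C@H]1CO[Si](C)(C)C(C)(C)C | intermediate
20 | (2R,5aS,7R,9aS)-diol | CC1=CC[C@H]2C(C)(C)[C@H](O)CC[C@]2(C)O[C@H]1CO | intermediate
21 | (2R,5aS,7S,9aS)-dibromide | CC1=CC[C@H]2C(C)(C)[C@@H](Br)CC[C@]2(C)O[C@H]1CBr | intermediate
22 | (2R,3R,4R,5aS,7S,9aS)-3,4-epoxide | C[C@@]12O[C@@H]1C[C@H]3C(C)(C)[C@@H](Br)CC[C@]3(C)O[C@H]2CBr | intermediate
23 | (2R,4R,5aS,7S,9aS)-7-bromo-2-(bromomethyl)-6,6,9a-trimethyl-3-methylidenedecahydro-1-benzoxepin-4-ol | C=C1[C@H](O)C[C@H]2C(C)(C)[C@@H](Br)CC[C@]2(C)O[C@H]1CBr | target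

**Step count**
- Total step count: 17.
- Longest linear sequence: 14 steps (steps 1–4 and 8–17).

**Steps most likely to fail**

1. Step 12.
   - What may go wrong: bonding of C9 to the wrong face of the planar C9a radical would give a cis fusion. H-atom transfer to the ring alkene, β-scission of the allylic C2–O1 bond of the radical, or solvolysis of the enol ether may also intervene.
   - Fallback: it sets out from 16 and generates the radical by group abstraction instead of HAT, at low temperature, without metal hydride and without protic solvent.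
   - Benzeneselenol adds across the enol ether in the Markovnikov sense (CH2Cl2, −20 °C) to give the O,Se-ketal Weinreb amide F1 (C9a epimers, both usable).
   - Vinylmagnesium bromide converts it into the O,Se-ketal vinyl ketone F2.
   - Bu3SnH with Et3B/air in toluene at −78 °C abstracts the phenylselanyl group. The same radical then cyclises at a temperature where facial discrimination is sharper and the alkenes are not touched. The route is rejoined at 18.

2. Step 15.
   - What may go wrong: the axial neopentyl-type alkoxyphosphonium ion may undergo E2 loss towards C8 or methyl migration instead of SN2 displacement.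
   - Fallback: it sets out from 18 and puts the bromine on C7 by radical chemistry rather than by substitution.
   - Hydrazine hydrate (Et3N, EtOH, reflux) gives the C7 hydrazone F3.
   - CuBr2/t-BuOLi in THF oxidises it to the 7,7-dibromide F4.
   - One equivalent of Bu3SnH (Et3B/air, −78 °C) removes one bromine. The α-bromo radical should take hydrogen along the unhindered axial β-trajectory, which gives the equatorial 7S bromide silyl ether F5.
   - TBAF frees the primary alcohol F6, and an ordinary Appel reaction of this unhindered alcohol rejoins the route at 21.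

3. Step 17.
   - What may go wrong: the amide base may cause dehydrobromination, or it may remove H-2 instead of a methyl proton.
   - Fallback: it sets out from 22 and replaces the base-induced elimination by a radical opening.
   - Cp2TiCl (Cp2TiCl2, Mn, THF, rt, no hydrogen donor) cleaves C3–O homolytically to the tertiary C3 radical.
   - A second Ti(III) removes a hydrogen atom from the 3-methyl group, and work-up should give 23 directly (no new compound, F0).

**Further compounds**
F1 | step 12 | O,Se-ketal Weinreb amide (9a-methyl-9a-phenylselanyl, C9a epimers) | CC1=CC[C@@H](C(C)(C)C(=O)N(C)OC)C(C)([Se]c2ccccc2)O[C@H]1CO[Si](C)(C)C(C)(C)C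
F2 | step 12 | O,Se-ketal vinyl ketone (C9a epimers) | CC1=CC[C@@H](C(C)(C)C(=O)C=C)C(C)([Se]c2ccccc2)O[C@H]1CO[Si](C)(C)C(C)(C)C
F3 | step 15 | C7 hydrazone of 18 | CC1=CC[C@H]2C(C)(C)C(=NN)CC[C@]2(C)O[C@H]1CO[Si](C)(C)C(C)(C)C
F4 | step 15 | 7,7-dibromide | CC1=CC[C@H]2C(C)(C)C(Br)(Br)CC[C@]2(C)O[C@H]1CO[Si](C)(C)C(C)(C)C
F5 | step 15 | (7S)-bromide silyl ether | CC1=CC[C@H]2C(C)(C)[C@@H](Br)CC[C@]2(C)O[C@H]1CO[Si](C)(C)C(C)(C)C
F6 | step 15 | (7S)-bromide primary alcohol | CC1=CC[C@H]2C(C)(C)[C@@H](Br)CC[C@]2(C)O[C@H]1CO
F0 | step 17 | none | none
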